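Ring order: ring A comes from dimedone, ring B is closed second.
Target ⇐ endocyclic primary allylic alcohol (C14–OH, C7=C8) by reductive 1,3-transposition, so the exocyclic C7=CH2 is made last; C9 carbinol ⇐ C9 ketone by a ketoreductase; C10–Br ⇐ α'-bromination of the ring A enone.
Ring B trans C2–Br/C3–Cl ⇐ C2=C3 alkene via epoxide, bromide opening and chloride substitution with retention; the enone ⇐ spirocyclic vinylogous ester by Stork–Danheiser transposition with a hydroxymethyl anion equivalent.
Ring B ⇐ ring-closing metathesis of allyl and 3-methylbut-3-enyl arms on C6; C6 ⇐ Pd-catalysed enantioselective decarboxylative allylation of an achiral enol carbonate.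

Assumption: spiro compounds carry chamigrane (spiro[5.5]undecane) locants: C6 spiro, ring B = C1–C5, ring A = C7–C11, C14 = exocyclic carbon on C7.
Assumption: stannane 11 and the PHOX ligand are purchasable; the ligand enantiomer in step 5 is assigned by analogy with the known (S)-ligand → (S)-2-allyl-2-methylcyclohexanone correlation.
Assumption: the C6 descriptor changes from S to R at compound 20 only through a CIP priority change; its geometry is set once in step 5 and never altered.

Step 1
Reactants: 1 dimedone (5,5-dimethylcyclohexane-1,3-dione); 2 isobutanol (2-methylpropan-1-ol)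
Product: 3 3-isobutoxy-5,5-dimethylcyclohex-2-en-1-one
Conditions: TsOH·H2O (cat.), toluene, reflux, Dean–Stark
Reagents that add atoms: 2 isobutanol, CC(C)CO
Why: Acid-catalysed condensation of the enolized 1,3-dione with the alcohol under azeotropic water removal (vinylogous esterification) gives the vinylogous ester, and no stereocenter is formed.

Step 2
Reactants: 4 3-methylbut-3-en-1-ol
Product: 5 4-iodo-2-methylbut-1-ene
Conditions: I2, PPh3, imidazole, CH2Cl2, 0 °C → rt
Reagents that add atoms: iodine, [I][I]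
Why: Appel-type (Garegg–Samuelsson) iodination converts the primary alcohol into the iodide by SN2 displacement of an alkoxyphosphonium ion without touching the alkene.

Step 3
Reactants: 3 3-isobutoxy-5,5-dimethylcyclohex-2-en-1-one; 5 4-iodo-2-methylbut-1-ene
Product: 6 rac-3-isobutoxy-5,5-dimethyl-6-(3-methylbut-3-en-1-yl)cyclohex-2-en-1-one
Conditions: LiN(iPr)2 (1.1 equiv), THF, −78 °C; then 5, −78 °C → rt
Reagents that add atoms: 5 4-iodo-2-methylbut-1-ene, CC(=C)CCI
Why: Kinetic deprotonation of a 3-alkoxyenone occurs at the α'-carbon (Stork–Danheiser α'-alkylation) and the enolate is alkylated by the primary iodide; the C–H centre formed is racemic and is erased again in step 4.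

Step 4
Reactants: 6 rac-3-isobutoxy-5,5-dimethyl-6-(3-methylbut-3-en-1-yl)cyclohex-2-en-1-one; 7 allyl chloroformate
Product: 8 allyl 5-isobutoxy-3,3-dimethyl-2-(3-methylbut-3-en-1-yl)cyclohexa-1,5-dien-1-yl carbonate
Conditions: LiN(iPr)2, TMEDA, THF, −78 → 0 °C; then 7, −78 °C
Reagents that add atoms: 7 allyl chloroformate, C=CCOC(=O)Cl
Why: A second kinetic α'-deprotonation gives the tetrasubstituted lithium enolate, which the hard chloroformate acylates on oxygen (enolate O-acylation) to give an achiral enol carbonate.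

Step 5
Reactants: 8 allyl 5-isobutoxy-3,3-dimethyl-2-(3-methylbut-3-en-1-yl)cyclohexa-1,5-dien-1-yl carbonate
Product: 9 (S)-6-allyl-3-isobutoxy-5,5-dimethyl-6-(3-methylbut-3-en-1-yl)cyclohex-2-en-1-one
Conditions: Pd(dmdba)2 [bis(3,5,3',5'-tetramethoxydibenzylideneacetone)palladium] (5 mol %), (R)-(CF3)3-t-BuPHOX [(R)-4-tert-butyl-2-{2-[bis(4-(trifluoromethyl)phenyl)phosphanyl]-5-(trifluoromethyl)phenyl}-4,5-dihydrooxazole] (6 mol %), benzene, 25 °C
Reagents that add atoms: none
Why: Zerovalent palladium ionizes the allyl carbonate, CO2 is lost, and the PHOX-ligated π-allylpalladium enolate recombines on one enolate face (decarboxylative asymmetric allylic alkylation), which sets the quaternary C6 as S as the first stereocenter of defined configuration; the electron-poor ligand is used because the new centre sits next to the gem-dimethyl carbon.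

Step 6
Reactants: 9 (S)-6-allyl-3-isobutoxy-5,5-dimethyl-6-(3-methylbut-3-en-1-yl)cyclohex-2-en-1-one
Product: 10 (6S)-9-isobutoxy-3,11,11-trimethylspiro[5.5]undeca-2,8-dien-7-one
Conditions: second-generation Grubbs catalyst (H2IMes)(PCy3)Cl2Ru=CHPh (5 mol %), CH2Cl2, 40 °C
Reagents that add atoms: none
Why: Ring-closing olefin metathesis between the allyl and isopropenyl alkenes closes the six-membered ring B as its trisubstituted C2=C3 alkene with loss of ethene, while the push-pull enol ether alkene is inert and C6 is untouched.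

Step 7
Reactants: 10 (6S)-9-isobutoxy-3,11,11-trimethylspiro[5.5]undeca-2,8-dien-7-one; 11 tributyl[(methoxymethoxy)methyl]stannane
Product: 13 (6S)-7-[(methoxymethoxy)methyl]-3,11,11-trimethylspiro[5.5]undeca-2,7-dien-9-one, via tertiary allylic alcohol 12 (not isolated)
Conditions: 11, n-BuLi, THF, −78 °C; CeCl3, −78 °C; then 10, −78 → 0 °C; then 1 M HCl, 0 °C → rt
Reagents that add atoms: 11 tributyl[(methoxymethoxy)methyl]stannane, CCCC[Sn](CCCC)(CCCC)COCOC; water, O
Why: Tin–lithium exchange gives an α-alkoxymethyl nucleophile (hydroxymethyl anion equivalent) whose organocerium form adds 1,2 to the hindered vinylogous ester carbonyl, and aqueous acid then ionizes the tertiary allylic alcohol and hydrolyses the enol ether to the transposed enone (Stork–Danheiser carbonyl transposition), destroying the transient C7 carbinol centre.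

Step 8
Reactants: 13 (6S)-7-[(methoxymethoxy)methyl]-3,11,11-trimethylspiro[5.5]undeca-2,7-dien-9-one
Product: 14 (6S)-7-(hydroxymethyl)-3,11,11-trimethylspiro[5.5]undeca-2,7-dien-9-one
Conditions: conc. HCl (cat.), MeOH, 40 °C
Reagents that add atoms: none
Why: Acid-catalysed transacetalization to methanol (acetal cleavage) removes the methoxymethyl group, and the allylic C14 position does not ionize because it is conjugated to the enone.

Step 9
Reactants: 14 (6S)-7-(hydroxymethyl)-3,11,11-trimethylspiro[5.5]undeca-2,7-dien-9-one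
Product: 15 (6S)-7-[(tert-butyldiphenylsilyloxy)methyl]-3,11,11-trimethylspiro[5.5]undeca-2,7-dien-9-one
Conditions: TBDPSCl, imidazole, DMF, rt
Reagents that add atoms: tert-butyl(chloro)diphenylsilane, CC(C)(C)[Si](Cl)(c1ccccc1)c1ccccc1
Why: Imidazole-promoted silylation of the unhindered primary alcohol (silyl ether formation) installs an acid-robust group that survives HCl in step 12 and adds bulk on the C7 side of ring B.

Step 10
Reactants: 15 (6S)-7-[(tert-butyldiphenylsilyloxy)methyl]-3,11,11-trimethylspiro[5.5]undeca-2,7-dien-9-one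
Product: 16 (2R,3S,6S)-7-[(tert-butyldiphenylsilyloxy)methyl]-2,3-epoxy-3,11,11-trimethylspiro[5.5]undec-7-en-9-one (oxirane oxygen trans to C7)
Conditions: mCPBA, NaHCO3, CH2Cl2, 0 °C
Reagents that add atoms: 3-chloroperoxybenzoic acid, OOC(=O)c1cccc(Cl)c1
Why: The electron-rich trisubstituted C2=C3 alkene is epoxidized far faster than the electron-poor enone (Prilezhaev epoxidation), and the peracid is expected to approach the ring B face opposite the C7 arm that carries the bulky silyloxymethyl group, which sets C2 and C3 with the oxygen trans to C7.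

Step 11
Reactants: 16 (2R,3S,6S)-7-[(tert-butyldiphenylsilyloxy)methyl]-2,3-epoxy-3,11,11-trimethylspiro[5.5]undec-7-en-9-one
Product: 17 (2S,3S,6S)-2-bromo-7-[(tert-butyldiphenylsilyloxy)methyl]-3-hydroxy-3,11,11-trimethylspiro[5.5]undec-7-en-9-one
Conditions: Li2NiBr4 (0.4 M stock solution in THF), 0 °C → rt
Reagents that add atoms: dilithium tetrabromonickelate, [Li+].[Li+].[Ni+2].[Br-].[Br-].[Br-].[Br-]
Why: The soft bromide of Li2NiBr4 opens the trisubstituted epoxide by SN2 attack at the less substituted C2 with inversion (trans-diaxial Fürst–Plattner opening), which puts bromine on C2 cis to C7 and leaves the tertiary C3 carbinol configuration unchanged.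

Step 12
Reactants: 17 (2S,3S,6S)-2-bromo-7-[(tert-butyldiphenylsilyloxy)methyl]-3-hydroxy-3,11,11-trimethylspiro[5.5]undec-7-en-9-one
Product: 18 (2S,3S,6S)-2-bromo-7-[(tert-butyldiphenylsilyloxy)methyl]-3-chloro-3,11,11-trimethylspiro[5.5]undec-7-en-9-one
Conditions: HCl (4 M in 1,4-dioxane, 5 equiv), CH2Cl2, −20 → 0 °C
Reagents that add atoms: hydrogen chloride, Cl
Why: Ionization of the protonated tertiary alcohol is assisted by the antiperiplanar C2 bromine (neighbouring-group participation through a bromonium ion) and chloride opens that ion at the tertiary carbon from the side the hydroxyl left, so C3–Cl forms with net retention, trans to bromine.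

Step 13
Reactants: 18 (2S,3S,6S)-2-bromo-7-[(tert-butyldiphenylsilyloxy)methyl]-3-chloro-3,11,11-trimethylspiro[5.5]undec-7-en-9-one
Product: 20 (2S,3S,6R,10R)-2,10-dibromo-7-[(tert-butyldiphenylsilyloxy)methyl]-3-chloro-3,11,11-trimethylspiro[5.5]undec-7-en-9-one, via trimethylsilyl dienol ether 19 (not isolated)
Conditions: LiN(iPr)2 (1.15 equiv), Me3SiCl, THF, −78 °C; then NBS, THF, −78 → 0 °C; chromatography, 10S epimer re-equilibrated (Et3N, CH2Cl2) and recycled
Reagents that add atoms: N-bromosuccinimide, O=C1CCC(=O)N1Br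
Why: C10 is the only enolizable α-position of the enone, so kinetic deprotonation with in situ silylation gives the cross-conjugated silyloxydiene regiospecifically and NBS brominates it at C10 (α-bromination of a silyl enol ether); C10 forms as an epimer mixture whose 10R member is separated, while the 10S member is returned through the enol, since no β-hydrogen allows HBr loss.

Step 14
Reactants: 20 (2S,3S,6R,10R)-2,10-dibromo-7-[(tert-butyldiphenylsilyloxy)methyl]-3-chloro-3,11,11-trimethylspiro[5.5]undec-7-en-9-one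
Product: 21 (2S,3S,6R,10R)-2,10-dibromo-3-chloro-7-(hydroxymethyl)-3,11,11-trimethylspiro[5.5]undec-7-en-9-one
Conditions: HF·pyridine, THF, 0 °C → rt
Reagents that add atoms: none
Why: Fluoride-driven Si–O cleavage (desilylation) under non-basic conditions frees the primary alcohol without epimerizing the α-bromo ketone or eliminating the alkyl halides.

Step 15
Reactants: 21 (2S,3S,6R,10R)-2,10-dibromo-3-chloro-7-(hydroxymethyl)-3,11,11-trimethylspiro[5.5]undec-7-en-9-one
Product: 22 (2S,3S,6R,9S,10R)-2,10-dibromo-3-chloro-7-(hydroxymethyl)-3,11,11-trimethylspiro[5.5]undec-7-en-9-ol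
Conditions: ketoreductase (NADPH-dependent alcohol dehydrogenase class, picked from a screening panel), NADP+ (cat.), i-PrOH (15% v/v), DMSO (5% v/v), KH2PO4/K2HPO4 buffer pH 7.0, MgSO4, 30 °C
Reagents that add atoms: none
Why: The ketoreductase transfers hydride from NADPH to one face of the C9 carbonyl under catalyst control (enzymatic asymmetric ketone reduction with isopropanol-coupled cofactor recycling), which sets C9 as S, cis to the C10 bromine, at neutral pH where the alkene and the halides are untouched.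

Step 16
Reactants: 22 (2S,3S,6R,9S,10R)-2,10-dibromo-3-chloro-7-(hydroxymethyl)-3,11,11-trimethylspiro[5.5]undec-7-en-9-ol
Product: 25 (2S,3S,6R,9S,10R)-2,10-dibromo-3-chloro-3,11,11-trimethyl-7-methylidenespiro[5.5]undecan-9-ol, via N-allyl sulfonylhydrazine 23 (not isolated), via allylic diazene 24 (not isolated)
Conditions: PPh3, DEAD, 2-nitrobenzenesulfonylhydrazide (1.1 equiv each), THF, −30 °C → rt
Reagents that add atoms: none
Why: Mitsunobu N-alkylation of the sulfonylhydrazide by the primary allylic alcohol, loss of sulfinic acid and retro-ene loss of N2 from the allylic diazene (Myers reductive 1,3-transposition) deliver hydrogen to C8 and move the alkene to the exocyclic C7=C14 position; the hindered secondary C9 alcohol does not compete and no stereocenter is touched.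

Compound list
1 | dimedone (5,5-dimethylcyclohexane-1,3-dione) | CC1(C)CC(=O)CC(=O)C1 | starting material
2 | isobutanol (2-methylpropan-1-ol) | CC(C)CO | starting material
3 | 3-isobutoxy-5,5-dimethylcyclohex-2-en-1-one | CC(C)COC1=CC(=O)CC(C)(C)C1 | intermediate
4 | 3-methylbut-3-en-1-ol | CC(=C)CCO | starting material
5 | 4-iodo-2-methylbut-1-ene | CC(=C)CCI | intermediate
6 | rac-3-isobutoxy-5,5-dimethyl-6-(3-methylbut-3-en-1-yl)cyclohex-2-en-1-one | CC(C)COC1=CC(=O)C(CCC(C)=C)C(C)(C)C1 | intermediate
7 | allyl chloroformate (prop-2-en-1-yl carbonochloridate) | C=CCOC(=O)Cl | starting material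
8 | allyl 5-isobutoxy-3,3-dimethyl-2-(3-methylbut-3-en-1-yl)cyclohexa-1,5-dien-1-yl carbonate | C=CCOC(=O)OC1=C(CCC(C)=C)C(C)(C)CC(OCC(C)C)=C1 | intermediate
9 | (S)-6-allyl-3-isobutoxy-5,5-dimethyl-6-(3-methylbut-3-en-1-yl)cyclohex-2-en-1-one | CC(C)COC1=CC(=O)[C@](CC=C)(CCC(C)=C)C(C)(C)C1 | intermediate
10 | (6S)-9-isobutoxy-3,11,11-trimethylspiro[5.5]undeca-2,8-dien-7-one | CC(C)COC1=CC(=O)[C@@]2(CC=C(C)CC2)C(C)(C)C1 | intermediate
11 | tributyl[(methoxymethoxy)methyl]stannane | CCCC[Sn](CCCC)(CCCC)COCOC | starting material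
12 | (6S)-9-isobutoxy-7-[(methoxymethoxy)methyl]-3,11,11-trimethylspiro[5.5]undeca-2,8-dien-7-ol (both C7 epimers) | COCOCC1(O)C=C(OCC(C)C)CC(C)(C)[C@@]12CCC(C)=CC2 | intermediate
13 | (6S)-7-[(methoxymethoxy)methyl]-3,11,11-trimethylspiro[5.5]undeca-2,7-dien-9-one | COCOCC1=CC(=O)CC(C)(C)[C@@]12CCC(C)=CC2 | intermediate
14 | (6S)-7-(hydroxymethyl)-3,11,11-trimethylspiro[5.5]undeca-2,7-dien-9-one | OCC1=CC(=O)CC(C)(C)[C@@]12CCC(C)=CC2 | intermediate
15 | (6S)-7-[(tert-butyldiphenylsilyloxy)methyl]-3,11,11-trimethylspiro[5.5]undeca-2,7-dien-9-one | CC(C)(C)[Si](c3ccccc3)(c4ccccc4)OCC1=CC(=O)CC(C)(C)[C@@]12CCC(C)=CC2 | intermediate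
16 | (2R,3S,6S)-7-[(tert-butyldiphenylsilyloxy)methyl]-2,3-epoxy-3,11,11-trimethylspiro[5.5]undec-7-en-9-one | CC(C)(C)[Si](c3ccccc3)(c4ccccc4)OCC1=CC(=O)CC(C)(C)[C@@]12CC[C@]5(C)O[C@@H]5C2 | intermediate
17 | (2S,3S,6S)-2-bromo-7-[(tert-butyldiphenylsilyloxy)methyl]-3-hydroxy-3,11,11-trimethylspiro[5.5]undec-7-en-9-one | CC(C)(C)[Si](c3ccccc3)(c4ccccc4)OCC1=CC(=O)CC(C)(C)[C@@]12CC[C@](C)(O)[C@@H](Br)C2 | intermediate
18 | (2S,3S,6S)-2-bromo-7-[(tert-butyldiphenylsilyloxy)methyl]-3-chloro-3,11,11-trimethylspiro[5.5]undec-7-en-9-one | CC(C)(C)[Si](c3ccccc3)(c4ccccc4)OCC1=CC(=O)CC(C)(C)[C@@]12CC[C@](C)(Cl)[C@@H](Br)C2 | intermediate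
19 | (2S,3S,6S)-2-bromo-7-[(tert-butyldiphenylsilyloxy)methyl]-3-chloro-3,11,11-trimethyl-9-(trimethylsilyloxy)spiro[5.5]undeca-7,9-diene | CC(C)(C)[Si](c3ccccc3)(c4ccccc4)OCC1=CC(O[Si](C)(C)C)=CC(C)(C)[C@@]12CC[C@](C)(Cl)[C@@H](Br)C2 | intermediate
20 | (2S,3S,6R,10R)-2,10-dibromo-7-[(tert-butyldiphenylsilyloxy)methyl]-3-chloro-3,11,11-trimethylspiro[5.5]undec-7-en-9-one | CC(C)(C)[Si](c3ccccc3)(c4ccccc4)OCC1=CC(=O)[C@H](Br)C(C)(C)[C@@]12CC[C@](C)(Cl)[C@@H](Br)C2 | intermediate
21 | (2S,3S,6R,10R)-2,10-dibromo-3-chloro-7-(hydroxymethyl)-3,11,11-trimethylspiro[5.5]undec-7-en-9-one | OCC1=CC(=O)[C@H](Br)C(C)(C)[C@@]12CC[C@](C)(Cl)[C@@H](Br)C2 | intermediate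
22 | (2S,3S,6R,9S,10R)-2,10-dibromo-3-chloro-7-(hydroxymethyl)-3,11,11-trimethylspiro[5.5]undec-7-en-9-ol | OCC1=C[C@H](O)[C@H](Br)C(C)(C)[C@@]12CC[C@](C)(Cl)[C@@H](Br)C2 | intermediate
23 | 1-{[(2S,3S,6R,9S,10R)-2,10-dibromo-3-chloro-9-hydroxy-3,11,11-trimethylspiro[5.5]undec-7-en-7-yl]methyl}-1-(2-nitrobenzenesulfonyl)hydrazine | NN(CC1=C[C@H](O)[C@H](Br)C(C)(C)[C@@]12CC[C@](C)(Cl)[C@@H](Br)C2)S(=O)(=O)c3ccccc3[N+](=O)[O-] | intermediate
24 | {[(2S,3S,6R,9S,10R)-2,10-dibromo-3-chloro-9-hydroxy-3,11,11-trimethylspiro[5.5]undec-7-en-7-yl]methyl}diazene | N=NCC1=C[C@H](O)[C@H](Br)C(C)(C)[C@@]12CC[C@](C)(Cl)[C@@H](Br)C2 | intermediate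
25 | (2S,3S,6R,9S,10R)-2,10-dibromo-3-chloro-3,11,11-trimethyl-7-methylidenespiro[5.5]undecan-9-ol (CNP0247242.3) | C=C1C[C@H](O)[C@H](Br)C(C)(C)[C@@]12CC[C@](C)(Cl)[C@@H](Br)C2 | target

Total step count: 16. Longest linear sequence: 15 steps (1 → 3 → 6 → 8 → 9 → 10 → 13 → 14 → 15 → 16 → 17 → 18 → 20 → 21 → 22 → 25; step 2 is a one-step side branch).

Steps most likely to fail

Step 5: the allylation must create a quaternary carbon next to the gem-dimethyl carbon, so conversion and enantiomeric excess may fall short. The fallback sets out from 3. The kinetic enolate of 3 (LiN(iPr)2, THF, −78 °C) is trapped with Me2N=CH2+ I− to give the Mannich base 6-[(dimethylamino)methyl]-3-isobutoxy-5,5-dimethylcyclohex-2-en-1-one F1. N-methylation (MeI) and NaHCO3-induced elimination then give the exocyclic enone 3-isobutoxy-5,5-dimethyl-6-methylidenecyclohex-2-en-1-one F2. A catalytic enantioselective Diels–Alder reaction of F2 with isoprene under a chiral oxazaborolidinium triflimide Lewis acid (para-regioselective, enone face chosen by the catalyst enantiomer) builds ring B and C6 in one event and comes back to the route at 10.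

Step 12: a tertiary chloride has to be made next to a secondary bromide, and E1 loss of a proton from the bromonium or tertiary cation can compete. The bromide opening of step 11, on the hindered C7 side, carries a similar risk. The fallback sets out from alkene 15 and adds the two halogens in one operation with Bu4N+ BrCl2− (CH2Cl2, −78 °C; Markovnikov, anti: bromine to C2, chloride to C3). The two trans adducts are separated and the one identical with 18 is carried on. It comes back at 18, bypasses steps 10 and 11, and makes no new compound (F0).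

Step 15: the enzyme may not accept the bulky, lipophilic polyhalogenated enone or may show the wrong facial preference. The fallback sets out from silyl ether 20 and uses substrate control: i-Bu2AlH (toluene, −78 °C) reduces the C9 carbonyl 1,2 from the face away from the axial C11 methyl. This gives the cis-bromohydrin (2S,3S,6R,9S,10R)-2,10-dibromo-7-[(tert-butyldiphenylsilyloxy)methyl]-3-chloro-3,11,11-trimethylspiro[5.5]undec-7-en-9-ol F3. HF·pyridine (THF, 0 °C) then removes the silyl group and the route is rejoined at 22.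

Further compounds
F1 | step 5 | 6-[(dimethylamino)methyl]-3-isobutoxy-5,5-dimethylcyclohex-2-en-1-one (racemic) | CC(C)COC1=CC(=O)C(CN(C)C)C(C)(C)C1
F2 | step 5 | 3-isobutoxy-5,5-dimethyl-6-methylidenecyclohex-2-en-1-one | CC(C)COC1=CC(=O)C(=C)C(C)(C)C1
F0 | step 12 | none | none
F3 | step 15 | (2S,3S,6R,9S,10R)-2,10-dibromo-7-[(tert-butyldiphenylsilyloxy)methyl]-3-chloro-3,11,11-trimethylspiro[5.5]undec-7-en-9-ol | CC(C)(C)[Si](c3ccccc3)(c4ccccc4)OCC1=C[C@H](O)[C@H](Br)C(C)(C)[C@@]12CC[C@](C)(Cl)[C@@H](Br)C2
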